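A direct plan would join the ring-C aldehyde A1 to a 2-silyloxy-3-methylfuran by a catalytic asymmetric vinylogous aldol reaction (butenolide A2). It would then protect the carbinol, formylate the arene, build ring A by a thermal Diels–Alder reaction on the butenolide and close ring B by aldol condensation (enone A3), before carbonyl reduction and oxidation to the quinone.
Its weakest steps would be:
- the aldol that sets C6 and C7, because one catalyst would have to fix both the absolute and the relative sense on a di-ortho-substituted, electron-rich aldehyde;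
- the cycloaddition that sets C4 and C5, because an α-methyl butenolide would be a hindered, sluggish dienophile (about 170 °C) whose facial bias would come only from an exocyclic centre;
- the silylation of the benzylic carbinol, which would add a step without adding complexity.

The new route disconnects ring B across C5–C6 and C10–C20 to a 2-benzopyrylium-4-olate and the C5=C10 double bond of a ring-A cyclohexenol that is tied to it as the O11–C1 aryl ether. It exploits that C6 and C20 are 1,5-related through C7–C9, so the C6 oxygen can be the ylide oxygen and C7 its carbonyl. One intramolecular (5+2) cycloaddition closes the seven-membered ring and relays C1 to C5 and C6; the bridging oxygen later becomes the lactone oxygen and the tether oxygen the C1 hydroxyl. No double stereodifferentiating aldol, no hindered Diels–Alder reaction and no carbinol protection remain.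

Key step: step 10

Remark on the chemistry (assumption): base-induced loss of acetate from a 1-acetoxyisochroman-4-one is taken to give the 2-benzopyrylium-4-olate in the way 6-acetoxypyran-3-ones give 3-oxidopyrylium ylides.
Remark on notation: atoms are numbered as in the 9(10→20)abeo-abietane skeleton; α is the face of H5. Ethyl 2-methyl-3-oxopropanoate is taken as commercially available.

Step 1
Reactants: 1 1,3-dimethoxybenzene; 2 acetone
Product: 4 1,3-dimethoxy-2-(propan-2-yl)benzene, via benzylic carbinol 3 (not isolated)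
Conditions: n-BuLi, THF, 0 °C → rt; acetone, −78 → 0 °C; H2O; then Et3SiH, CF3CO2H, CH2Cl2, 0 °C → rt
Reagents that add atoms: none
Why: Directed ortho-lithiation between the two methoxy groups, addition to acetone and ionic hydrogenation of the tertiary benzylic alcohol (cation flanked by two methoxy groups) should place the isopropyl group at the future C13; no stereocentre is formed.

Step 2
Reactants: 4 1,3-dimethoxy-2-(propan-2-yl)benzene; 5 2-chloro-2-oxoethyl acetate (acetoxyacetyl chloride)
Product: 6 2-[2,4-dimethoxy-3-(propan-2-yl)phenyl]-2-oxoethyl acetate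
Conditions: TiCl4, CH2Cl2, −20 → 0 °C
Reagents that add atoms: none
Why: Friedel–Crafts acylation at the position ortho and para to the methoxy groups (both such positions are equivalent by symmetry) should install C7 and C6 with the C6 oxygen already in place as its acetate.

Step 3
Reactants: 6 2-[2,4-dimethoxy-3-(propan-2-yl)phenyl]-2-oxoethyl acetate; 7 dichloromethyl methyl ether
Product: 8 2-[5-formyl-2,4-dimethoxy-3-(propan-2-yl)phenyl]-2-oxoethyl acetate
Conditions: Cl2CHOMe, TiCl4, CH2Cl2, 0 °C → rt; H2O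
Reagents that add atoms: water, O
Why: Rieche formylation should go to the only position that is ortho and para to the methoxy groups and meta to the acyl group (future C11), which gives the handle for the phenol.

Step 4
Reactants: 8 2-[5-formyl-2,4-dimethoxy-3-(propan-2-yl)phenyl]-2-oxoethyl acetate
Product: 10 2-[5-hydroxy-2,4-dimethoxy-3-(propan-2-yl)phenyl]-2-oxoethyl acetate, via aryl formate 9 (not isolated)
Conditions: mCPBA, CH2Cl2, 0 °C → rt; then Et3N, MeOH, 0 °C
Reagents that add atoms: meta-chloroperoxybenzoic acid, OOC(=O)c1cccc(Cl)c1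
Why: Dakin-type Baeyer–Villiger oxidation (aryl migration favoured by ortho and para methoxy groups, the aryl ketone reacting far more slowly) and mild methanolysis of the labile aryl formate should give the C11 phenol while the primary acetate survives.

Step 5
Reactants: 10 2-[5-hydroxy-2,4-dimethoxy-3-(propan-2-yl)phenyl]-2-oxoethyl acetate; 7 dichloromethyl methyl ether
Product: 11 2-[2-formyl-3-hydroxy-4,6-dimethoxy-5-(propan-2-yl)phenyl]-2-oxoethyl acetate
Conditions: Cl2CHOMe, TiCl4, CH2Cl2, 0 °C → rt; H2O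
Reagents that add atoms: water, O
Why: Titanium phenoxide-directed ortho-formylation (Rieche conditions) should attack the last free ring position, ortho to the hydroxyl, and so bring in C20 on C9.

Step 6
Reactants: 12 ethyl 2-methyl-3-oxopropanoate; 13 but-3-en-2-one
Product: 15 ethyl (1S)-1-methyl-4-oxocyclohex-2-ene-1-carboxylate, via Michael adduct 14 (not isolated)
Conditions: 9-amino(9-deoxy)epi-cinchona-alkaloid 3,5-bis(trifluoromethyl)phenyl thiourea (10 mol %; quinine- or quinidine-derived pseudoenantiomer chosen for the 2S adduct), toluene, −20 °C; then TsOH·H2O (20 mol %), toluene, 80 °C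
Reagents that add atoms: none
Why: Catalytic enantioselective Michael addition of the enolised α-formyl ester inside the hydrogen-bonded ion pair should set the quaternary C4 (S), and the Robinson-type aldol condensation of the methyl ketone onto the aldehyde (the only six-membered closure) should give the enone without touching that centre.

Step 7
Reactants: 15 ethyl (1S)-1-methyl-4-oxocyclohex-2-ene-1-carboxylate
Product: 16 ethyl (1S,4S)-4-hydroxy-1-methylcyclohex-2-ene-1-carboxylate
Conditions: (R)-2-methyl-CBS-oxazaborolidine [(R)-1-methyl-3,3-diphenyltetrahydro-1H,3H-pyrrolo[1,2-c][1,3,2]oxazaborole] (10 mol %), catecholborane, toluene, −78 °C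
Reagents that add atoms: none
Why: Corey–Bakshi–Shibata 1,2-reduction under catalyst control (the alkene arm acting as the large group) should give the S carbinol at the future C1, trans to the ester, the remote C4 centre exerting little bias.

Step 8
Reactants: 11 2-[2-formyl-3-hydroxy-4,6-dimethoxy-5-(propan-2-yl)phenyl]-2-oxoethyl acetate; 16 ethyl (1S,4S)-4-hydroxy-1-methylcyclohex-2-ene-1-carboxylate
Product: 17 ethyl (1S,4R)-4-{3-[(acetyloxy)acetyl]-2-formyl-4,6-dimethoxy-5-(propan-2-yl)phenoxy}-1-methylcyclohex-2-ene-1-carboxylate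
Conditions: PPh3, DIAD, toluene, 0 °C → rt
Reagents that add atoms: none
Why: Mitsunobu etherification of the acidic salicylaldehyde-type phenol should proceed by SN2 inversion at C1, placing the aryloxy group cis to the ester, while attack at the distal allyl terminus is blocked by the adjacent quaternary C4.

Step 9
Reactants: 17 ethyl (1S,4R)-4-{3-[(acetyloxy)acetyl]-2-formyl-4,6-dimethoxy-5-(propan-2-yl)phenoxy}-1-methylcyclohex-2-ene-1-carboxylate
Product: 18 ethyl (1S,4R)-4-{[1-hydroxy-5,7-dimethoxy-4-oxo-6-(propan-2-yl)-3,4-dihydro-1H-isochromen-8-yl]oxy}-1-methylcyclohex-2-ene-1-carboxylate (both anomers)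
Conditions: K2CO3 (0.2 equiv), MeOH, 0 °C
Reagents that add atoms: none
Why: Transesterification should free the C6 hydroxyl, which closes onto the neighbouring aldehyde to the six-membered lactol (a 1-hydroxyisochroman-4-one), the precursor of the ylide; the hindered quaternary ethyl ester should not react.

Step 10
Reactants: 18 ethyl (1S,4R)-4-{[1-hydroxy-5,7-dimethoxy-4-oxo-6-(propan-2-yl)-3,4-dihydro-1H-isochromen-8-yl]oxy}-1-methylcyclohex-2-ene-1-carboxylate
Product: 21 ethyl 1β,11:6α,20-diepoxy-12,14-dimethoxy-7-oxo-9(10→20)abeo-abieta-8,11,13-trien-19-oate (5α-H,10α-H; oxa-bridged pentacycle), via anomeric acetate 19 (not isolated), via benzopyrylium olate 20 (not isolated)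
Conditions: Ac2O, Et3N, DMAP (cat.), CH2Cl2, 0 °C; then DBU, MeCN (0.01 M), 60 °C
Reagents that add atoms: none
Why: Base removes H6 of the anomeric acetate and acetate leaves from C20 to give the 2-benzopyrylium-4-olate (a carbonyl ylide), which should add suprafacially across the tethered C5=C10 bond in an oxidopyrylium-type (5+2) cycloaddition, the closest known type being the intramolecular cycloaddition of such ylides with unactivated alkenes. Ring B is closed as the seven-membered carbocycle of an 8-oxabicyclo[3.2.1]octanone by forming C5–C6 and C10–C20, while the O11–C1 ether closes a temporary cis-fused chromane (six-membered tether ring). C5 and C6, and the transient C10 and C20, are all controlled by C1: the dipole hangs from the β-oxygen at C1 and can reach only the β-face of the alkene, so C6 and C20 bond cis to O1 and to the C4 ester. The two-atom tether allows only the regiochemistry C10 to C20 (six- against seven-membered tether ring) and only the endo mode with ring A under the aryl ketone bridge, which puts H5 syn to the bridging oxygen, that is the 5R,6R relationship of the trans-fused lactone. The step needs cycloaddition to outrun ylide dimerisation, which high dilution and the intramolecular trap should secure; the alkene is unactivated, but C10 is unhindered and C5 meets an unsubstituted ylide terminus.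

Step 11
Reactants: 21 ethyl 1β,11:6α,20-diepoxy-12,14-dimethoxy-7-oxo-9(10→20)abeo-abieta-8,11,13-trien-19-oate
Product: 22 ethyl 6α,20-epoxy-1β-hydroxy-12-methoxy-7,11,14-trioxo-9(10→20)abeo-abieta-8,12-dien-19-oate (5α-H,10α-H)
Conditions: (NH4)2Ce(NO3)6 (2.5 equiv), MeCN/H2O, 0 °C
Reagents that add atoms: water, O
Why: Oxidation of the para-dialkoxyarene by tetravalent cerium should give the 11,14-quinone through attack of water at the two ipso carbons, so that the C14 methyl leaves as methanol and the tether is cut on its aryl side, freeing the 1β-hydroxyl with retention; this has to precede alkene formation because a C10=C20 bond inside the chromane-bridged system would be a bridgehead alkene.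

Step 12
Reactants: 22 ethyl 6α,20-epoxy-1β-hydroxy-12-methoxy-7,11,14-trioxo-9(10→20)abeo-abieta-8,12-dien-19-oate
Product: 25 (1R,4S,5R,6R)-1-hydroxy-12-methoxy-7,11,14-trioxo-9(10→20)abeo-abieta-8,10(20),12-trien-19,6-olide, via bridged hydroquinone 23 (not isolated), via vinylhydroquinone lactone 24 (not isolated)
Conditions: Na2S2O4, THF/H2O, rt; then TsOH·H2O (0.3 equiv), toluene, 60 °C, N2; then Ag2O, MgSO4, Et2O, rt
Reagents that add atoms: none
Why: Reduction to the hydroquinone turns the C20–O bridge into an ortho-hydroxybenzyl ether that should ionise under acid to an ortho-quinone methide and tautomerise by loss of H10 to the conjugated C10=C20 styrene, while the liberated C6 hydroxyl lactonises onto the C19 ester on the same face of ring A with loss of ethanol and Ag2O restores the quinone; C5 and C6 are not touched.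

Step 13
Reactants: 25 (1R,4S,5R,6R)-1-hydroxy-12-methoxy-7,11,14-trioxo-9(10→20)abeo-abieta-8,10(20),12-trien-19,6-olide
Product: 27 (1R,4S,5R,6R,7S)-1,7-dihydroxy-12-methoxy-11,14-dioxo-9(10→20)abeo-abieta-8,10(20),12-trien-19,6-olide (12-O-methylballotiquinone), via hydroquinone carbinol 26 (not isolated)
Conditions: NaBH4, CeCl3·7H2O, MeOH/THF, −78 → −40 °C; then Ag2O, Et2O, rt
Reagents that add atoms: none
Why: Under Luche conditions hydride should first reduce the quinone to the hydroquinone and then the C7 ketone; with the lactone trans-fused to ring B the C5–C6 bond stands nearly perpendicular to the carbonyl plane, so Felkin–Anh attack anti to it comes from the β-face and gives the 7S alcohol cis to the lactone oxygen, after which Ag2O re-oxidises the ring.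

Step 14
Reactants: 27 (1R,4S,5R,6R,7S)-1,7-dihydroxy-12-methoxy-11,14-dioxo-9(10→20)abeo-abieta-8,10(20),12-trien-19,6-olide
Product: 28 ballotiquinone, (1R,4S,5R,6R,7S)-1,7,12-trihydroxy-11,14-dioxo-9(10→20)abeo-abieta-8,10(20),12-trien-19,6-olide
Conditions: aq. HClO4, THF, 40 °C
Reagents that add atoms: water, O
Why: Acid-catalysed addition–elimination of water at C12 should hydrolyse the vinylogous methyl ester of the quinone to the hydroxyquinone, the electron-poor ring keeping C1 and C7 from ionising, so no stereocentre changes.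

## Compound list

1 | 1,3-dimethoxybenzene | COc1cccc(OC)c1 | starting material
2 | acetone | CC(C)=O | starting material
3 | 2-(2,6-dimethoxyphenyl)propan-2-ol (not isolated) | COc1cccc(OC)c1C(C)(C)O | intermediate
4 | 1,3-dimethoxy-2-(propan-2-yl)benzene | COc1cccc(OC)c1C(C)C | intermediate
5 | 2-chloro-2-oxoethyl acetate (acetoxyacetyl chloride) | CC(=O)OCC(Cl)=O | starting material
6 | 2-[2,4-dimethoxy-3-(propan-2-yl)phenyl]-2-oxoethyl acetate | CC(=O)OCC(=O)c1ccc(OC)c(C(C)C)c1OC | intermediate
7 | dichloromethyl methyl ether | COC(Cl)Cl | starting material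
8 | 2-[5-formyl-2,4-dimethoxy-3-(propan-2-yl)phenyl]-2-oxoethyl acetate | CC(=O)OCC(=O)c1cc(C=O)c(OC)c(C(C)C)c1OC | intermediate
9 | 5-[(acetyloxy)acetyl]-2,4-dimethoxy-3-(propan-2-yl)phenyl formate (not isolated) | CC(=O)OCC(=O)c1cc(OC=O)c(OC)c(C(C)C)c1OC | intermediate
10 | 2-[5-hydroxy-2,4-dimethoxy-3-(propan-2-yl)phenyl]-2-oxoethyl acetate | CC(=O)OCC(=O)c1cc(O)c(OC)c(C(C)C)c1OC | intermediate
11 | 2-[2-formyl-3-hydroxy-4,6-dimethoxy-5-(propan-2-yl)phenyl]-2-oxoethyl acetate | CC(=O)OCC(=O)c1c(C=O)c(O)c(OC)c(C(C)C)c1OC | intermediate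
12 | ethyl 2-methyl-3-oxopropanoate | CCOC(=O)C(C)C=O | starting material
13 | but-3-en-2-one | CC(=O)C=C | starting material
14 | ethyl (2S)-2-formyl-2-methyl-5-oxohexanoate (not isolated) | CCOC(=O)[C@@](C=O)(C)CCC(C)=O | intermediate
15 | ethyl (1S)-1-methyl-4-oxocyclohex-2-ene-1-carboxylate | CCOC(=O)[C@@]1(C)CCC(=O)C=C1 | intermediate
16 | ethyl (1S,4S)-4-hydroxy-1-methylcyclohex-2-ene-1-carboxylate | CCOC(=O)[C@@]1(C)CC[C@H](O)C=C1 | intermediate
17 | ethyl (1S,4R)-4-{3-[(acetyloxy)acetyl]-2-formyl-4,6-dimethoxy-5-(propan-2-yl)phenoxy}-1-methylcyclohex-2-ene-1-carboxylate | CCOC(=O)[C@@]1(C)CC[C@@H](Oc2c(OC)c(C(C)C)c(OC)c(C(=O)COC(C)=O)c2C=O)C=C1 | intermediate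
18 | ethyl (1S,4R)-4-{[1-hydroxy-5,7-dimethoxy-4-oxo-6-(propan-2-yl)-3,4-dihydro-1H-isochromen-8-yl]oxy}-1-methylcyclohex-2-ene-1-carboxylate (both anomers) | CCOC(=O)[C@@]1(C)CC[C@@H](Oc2c(OC)c(C(C)C)c(OC)c3C(=O)COC(O)c23)C=C1 | intermediate
19 | ethyl (1S,4R)-4-{[1-(acetyloxy)-5,7-dimethoxy-4-oxo-6-(propan-2-yl)-3,4-dihydro-1H-isochromen-8-yl]oxy}-1-methylcyclohex-2-ene-1-carboxylate (not isolated) | CCOC(=O)[C@@]1(C)CC[C@@H](Oc2c(OC)c(C(C)C)c(OC)c3C(=O)COC(OC(C)=O)c23)C=C1 | intermediate
20 | 8-{[(1R,4S)-4-(ethoxycarbonyl)-4-methylcyclohex-2-en-1-yl]oxy}-5,7-dimethoxy-6-(propan-2-yl)-2-benzopyrylium-4-olate (not isolated) | CCOC(=O)[C@@]1(C)CC[C@@H](Oc2c(OC)c(C(C)C)c(OC)c3C([O-])=C[O+]=Cc23)C=C1 | intermediate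
21 | ethyl 1β,11:6α,20-diepoxy-12,14-dimethoxy-7-oxo-9(10→20)abeo-abieta-8,11,13-trien-19-oate (5α-H,10α-H) | CCOC(=O)[C@@]1(C)CC[C@H]2Oc3c(OC)c(C(C)C)c(OC)c4c3[C@H]5O[C@@H](C4=O)[C@@H]1[C@@H]25 | intermediate
22 | ethyl 6α,20-epoxy-1β-hydroxy-12-methoxy-7,11,14-trioxo-9(10→20)abeo-abieta-8,12-dien-19-oate (5α-H,10α-H) | CCOC(=O)[C@@]1(C)CC[C@@H](O)[C@@H]2[C@H]1[C@H]3O[C@@H]2C4=C(C3=O)C(=O)C(C(C)C)=C(OC)C4=O | intermediate
23 | ethyl 6α,20-epoxy-1β,11,14-trihydroxy-12-methoxy-7-oxo-9(10→20)abeo-abieta-8,11,13-trien-19-oate (not isolated) | CCOC(=O)[C@@]1(C)CC[C@@H](O)[C@@H]2[C@H]1[C@H]3O[C@@H]2c4c(C3=O)c(O)c(C(C)C)c(OC)c4O | intermediate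
24 | (1R,4S,5R,6R)-1,11,14-trihydroxy-12-methoxy-7-oxo-9(10→20)abeo-abieta-8,10(20),11,13-tetraen-19,6-olide (not isolated) | CC(C)c1c(OC)c(O)c2c(c1O)C(=O)[C@@H]1OC(=O)[C@@]3(C)CC[C@@H](O)C(=C2)[C@@H]13 | intermediate
25 | (1R,4S,5R,6R)-1-hydroxy-12-methoxy-7,11,14-trioxo-9(10→20)abeo-abieta-8,10(20),12-trien-19,6-olide | CC(C)C1=C(OC)C(=O)C2=C(C1=O)C(=O)[C@@H]1OC(=O)[C@@]3(C)CC[C@@H](O)C(=C2)[C@@H]13 | intermediate
26 | (1R,4S,5R,6R,7S)-1,7,11,14-tetrahydroxy-12-methoxy-9(10→20)abeo-abieta-8,10(20),11,13-tetraen-19,6-olide (not isolated) | CC(C)c1c(OC)c(O)c2c(c1O)[C@H](O)[C@@H]1OC(=O)[C@@]3(C)CC[C@@H](O)C(=C2)[C@@H]13 | intermediate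
27 | (1R,4S,5R,6R,7S)-1,7-dihydroxy-12-methoxy-11,14-dioxo-9(10→20)abeo-abieta-8,10(20),12-trien-19,6-olide | CC(C)C1=C(OC)C(=O)C2=C(C1=O)[C@H](O)[C@@H]1OC(=O)[C@@]3(C)CC[C@@H](O)C(=C2)[C@@H]13 | intermediate
28 | ballotiquinone | CC(C)C1=C(O)C(=O)C2=C(C1=O)[C@H](O)[C@@H]1OC(=O)[C@@]3(C)CC[C@@H](O)C(=C2)[C@@H]13 | target

Total step count: 14. Longest linear sequence: 12 steps (steps 1–5 and 8–14); steps 6 and 7 form the ring-A branch.

Steps most likely to fail:

Step 10 (key step). The ylide may dimerise or be quenched by proton transfer faster than it adds to the unactivated, tethered alkene. The fallback is an intermolecular cycloaddition onto the electron-poor enone; it sets out from 11 and 15 and comes back at 27. Phenol 11 would be methylated (MeI, K2CO3, acetone) to 2-[2-formyl-3,4,6-trimethoxy-5-(propan-2-yl)phenyl]-2-oxoethyl acetate F1, deacetylated (K2CO3, MeOH) to the lactol 1-hydroxy-5,7,8-trimethoxy-6-(propan-2-yl)-1H-isochromen-4(3H)-one F2 and acetylated to 5,7,8-trimethoxy-4-oxo-6-(propan-2-yl)-3,4-dihydro-1H-isochromen-1-yl acetate F3. DBU would convert this into 5,7,8-trimethoxy-6-(propan-2-yl)-2-benzopyrylium-4-olate F4, which enone 15 would trap with matched polarity (ylide C6 to the β-carbon C5) as ethyl 6α,20-epoxy-11,12,14-trimethoxy-1,7-dioxo-9(10→20)abeo-abieta-8,11,13-trien-19-oate F5. DBU would then open the bridge by retro-oxa-Michael elimination of H10 and the alkoxide would lactonise to (4S,5R,6R)-11,12,14-trimethoxy-1,7-dioxo-9(10→20)abeo-abieta-8,10(20),11,13-tetraen-19,6-olide F6. NaBH4/CeCl3·7H2O would give (1R,4S,5R,6R,7S)-1,7-dihydroxy-11,12,14-trimethoxy-9(10→20)abeo-abieta-8,10(20),11,13-tetraen-19,6-olide F7, and (NH4)2Ce(NO3)6 would give 27. Facial and endo selectivity would then rest on substrate bias alone, so isomers of F5 would probably have to be separated.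

Step 12. Ortho-quinone methide formation may be slow, or the α-ketol may epimerise at C6 before it lactonises. The fallback is a base-mediated opening; it sets out from 22 and comes back at 27. Dess–Martin oxidation of the C1 hydroxyl would give ethyl 6α,20-epoxy-12-methoxy-1,7,11,14-tetraoxo-9(10→20)abeo-abieta-8,12-dien-19-oate F8. Et3N or DBU would open the bridge by E1cB elimination of H10, now α to a ketone, and the alkoxide would lactonise to (4S,5R,6R)-12-methoxy-1,7,11,14-tetraoxo-9(10→20)abeo-abieta-8,10(20),12-trien-19,6-olide F9. NaBH4/CeCl3·7H2O followed by Ag2O would reduce both ketones (C1 from the α-face, C7 as in step 13) to 27.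

Step 13. Hydride may add to C7 with poor facial selectivity, or the ortho-hydroxybenzyl alkoxide present at the hydroquinone stage may be over-reduced. The fallback is a catalyst-controlled reduction on a protected hydroquinone; it sets out from 25 and comes back at 27. Na2S2O4 followed by TBSOTf and 2,6-lutidine would give (1R,4S,5R,6R)-1,11,14-tris[(tert-butyldimethylsilyl)oxy]-12-methoxy-7-oxo-9(10→20)abeo-abieta-8,10(20),11,13-tetraen-19,6-olide F10. Reduction with (S)-2-methyl-CBS-oxazaborolidine and catecholborane (aryl as the large group) would give (1R,4S,5R,6R,7S)-1,11,14-tris[(tert-butyldimethylsilyl)oxy]-7-hydroxy-12-methoxy-9(10→20)abeo-abieta-8,10(20),11,13-tetraen-19,6-olide F11. Bu4NF followed by Ag2O would give 27.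

## Further compounds

F1 | step 10 | 2-[2-formyl-3,4,6-trimethoxy-5-(propan-2-yl)phenyl]-2-oxoethyl acetate | CC(=O)OCC(=O)c1c(C=O)c(OC)c(OC)c(C(C)C)c1OC
F2 | step 10 | 1-hydroxy-5,7,8-trimethoxy-6-(propan-2-yl)-1H-isochromen-4(3H)-one | COc1c(C(C)C)c(OC)c(OC)c2C(O)OCC(=O)c12
F3 | step 10 | 5,7,8-trimethoxy-4-oxo-6-(propan-2-yl)-3,4-dihydro-1H-isochromen-1-yl acetate | COc1c(C(C)C)c(OC)c(OC)c2C(OC(C)=O)OCC(=O)c12
F4 | step 10 | 5,7,8-trimethoxy-6-(propan-2-yl)-2-benzopyrylium-4-olate | COc1c(C(C)C)c(OC)c(OC)c2C=[O+]C=C([O-])c12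
F5 | step 10 | ethyl 6α,20-epoxy-11,12,14-trimethoxy-1,7-dioxo-9(10→20)abeo-abieta-8,11,13-trien-19-oate (5α-H,10α-H) | CCOC(=O)[C@@]1(C)CCC(=O)[C@@H]2[C@H]1[C@H]3O[C@@H]2c4c(C3=O)c(OC)c(C(C)C)c(OC)c4OC
F6 | step 10 | (4S,5R,6R)-11,12,14-trimethoxy-1,7-dioxo-9(10→20)abeo-abieta-8,10(20),11,13-tetraen-19,6-olide | CC(C)c1c(OC)c(OC)c2c(c1OC)C(=O)[C@@H]1OC(=O)[C@@]3(C)CCC(=O)C(=C2)[C@@H]13
F7 | step 10 | (1R,4S,5R,6R,7S)-1,7-dihydroxy-11,12,14-trimethoxy-9(10→20)abeo-abieta-8,10(20),11,13-tetraen-19,6-olide | CC(C)c1c(OC)c(OC)c2c(c1OC)[C@H](O)[C@@H]1OC(=O)[C@@]3(C)CC[C@@H](O)C(=C2)[C@@H]13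
F8 | step 12 | ethyl 6α,20-epoxy-12-methoxy-1,7,11,14-tetraoxo-9(10→20)abeo-abieta-8,12-dien-19-oate (5α-H,10α-H) | CCOC(=O)[C@@]1(C)CCC(=O)[C@@H]2[C@H]1[C@H]3O[C@@H]2C4=C(C3=O)C(=O)C(C(C)C)=C(OC)C4=O
F9 | step 12 | (4S,5R,6R)-12-methoxy-1,7,11,14-tetraoxo-9(10→20)abeo-abieta-8,10(20),12-trien-19,6-olide | CC(C)C1=C(OC)C(=O)C2=C(C1=O)C(=O)[C@@H]1OC(=O)[C@@]3(C)CCC(=O)C(=C2)[C@@H]13
F10 | step 13 | (1R,4S,5R,6R)-1,11,14-tris[(tert-butyldimethylsilyl)oxy]-12-methoxy-7-oxo-9(10→20)abeo-abieta-8,10(20),11,13-tetraen-19,6-olide | CC(C)c1c(OC)c(O[Si](C)(C)C(C)(C)C)c2c(c1O[Si](C)(C)C(C)(C)C)C(=O)[C@@H]1OC(=O)[C@@]3(C)CC[C@@H](O[Si](C)(C)C(C)(C)C)C(=C2)[C@@H]13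
F11 | step 13 | (1R,4S,5R,6R,7S)-1,11,14-tris[(tert-butyldimethylsilyl)oxy]-7-hydroxy-12-methoxy-9(10→20)abeo-abieta-8,10(20),11,13-tetraen-19,6-olide | CC(C)c1c(OC)c(O[Si](C)(C)C(C)(C)C)c2c(c1O[Si](C)(C)C(C)(C)C)[C@H](O)[C@@H]1OC(=O)[C@@]3(C)CC[C@@H](O[Si](C)(C)C(C)(C)C)C(=C2)[C@@H]13
A1 | direct plan | 2,4,5-trimethoxy-3-(propan-2-yl)benzaldehyde | COc1c(C=O)cc(OC)c(OC)c1C(C)C
A2 | direct plan | (5R)-5-{(S)-hydroxy[2,4,5-trimethoxy-3-(propan-2-yl)phenyl]methyl}-3-methylfuran-2(5H)-one | COc1c(cc(OC)c(OC)c1C(C)C)[C@H](O)[C@@H]1OC(=O)C(C)=C1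
A3 | direct plan | (4S,5R,6R,7S)-7-[(tert-butyldimethylsilyl)oxy]-11,12,14-trimethoxy-1-oxo-9(10→20)abeo-abieta-8,10(20),11,13-tetraen-19,6-olide | CC(C)c1c(OC)c(OC)c2c(c1OC)[C@H](O[Si](C)(C)C(C)(C)C)[C@@H]1OC(=O)[C@@]3(C)CCC(=O)C(=C2)[C@@H]13
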